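**Atom labels used throughout:** ring O1, C2 (4‑hydroxyphenyl carbon), C3 (bears C6, the acetoxymethyl carbon), C4 (bears C7, the acetoxylated anisyl carbinol carbon), C5 (ring CH2).

## The problem

The target is a 2,3,4‑trisubstituted tetrahydrofuran with all three ring substituents trans (2R,3S,4R) and a fourth, exocyclic stereocentre at C7 (S). The ring centres can relay to one another: a fixed C3 steers C2 (aryl trans to the C3 arm) and C4 (epimerisable once α to a carbonyl, most stable trans to C3). C7 lies outside the ring and must be set by a face‑selective reaction at a C7 carbonyl, where C4 offers only a modest Felkin–Anh bias. Both benzylic C–O bonds (C2–O1 and C7–OAc) are para‑oxygenated, so they ionise under acid and are at risk under hydrogenolysis; a free phenol para to C2 invites quinone‑methide chemistry under strong base. The late steps must therefore be mild and close to neutral. Two aliphatic acetates stand beside one free phenol and one aryl methyl ether, so the two aryl oxygens must be differentiated from the start and the phenol released last. Constitutionally, C5 is an unsubstituted CH2 between O1 and C4, C2 is a cation‑stabilising benzylic carbon, and C4 must end up bonded to a carbonyl‑derived carbon. That is the pattern of a donor–acceptor cyclopropane (C2–C3–C4, geminal diester on C4) plus formaldehyde (O1–C5), with C3 as a spectator that carries the absolute configuration.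

## Retrosynthesis

**19 ⇒ 18 ⇒ 17 ⇒ 16 (O–acetyl, then O–silyl bonds).** A diol cannot be unmasked beside a silylated phenol without fluoride or acid, which would remove the aryl silyl ether first or ionise C7. The cut therefore goes back to triacetate 18, from which only the aryl acetate is removed, then to triol 17 and its bis‑silyl ether 16. This costs one step against a direct selective acylation, but each operation is basic or buffered. Compound 16 already holds the full skeleton and all four stereocentres; the forward steps must only leave the two benzylic C–O bonds untouched.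

**16 ⇒ 15 (C7–H).** Cutting C7–H is preferred to cutting C7–aryl at the alcohol level. Aryl‑metal addition to a C4 aldehyde would be steered by C4 toward the C7 epimer, whereas hydride addition to the aryl ketone is steered toward the required carbinol and can be reinforced by a chiral catalyst. Ketone 15 has one stereocentre fewer, and C4, now α to a ketone, becomes self‑correcting. The forward reduction must be face‑selective and non‑basic.

**15 ⇒ 13 + 14, and 13 ⇒ 12 (C7–aryl bond, C7–N for C7–O).** The anisyl ring is attached as aryl Grignard reagent 14 to Weinreb amide 13, which comes from methyl ester 12. Direct addition to the ester would over‑add, and an aldehyde route would need an extra oxidation. Ester 12 has no second arene and no C7 stereocentre. The forward steps must tolerate the two silyl ethers and stop at the ketone.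

**12 ⇒ 11 (C4–CO2Me).** Restoring a second ester on C4 removes the C4 stereocentre and turns C4 into the geminal‑diester acceptor that the ring construction needs. The forward step must remove one ester cleanly (dealkoxycarbonylation) and leave C4 in, or correctable to, the trans arrangement.

**11 ⇒ 9 + 10 (O1–C2 and C4–C5).** This is the central cut. Etherification cuts (O1–C2 or O1–C5 alone) would need an acyclic chain with three defined centres, and a C3–C4 cut has no obvious polar logic. Removing formaldehyde 10 leaves cis‑cyclopropane 9, in which only C3 must survive, because C2 is re‑set by inversion. The forward reaction must open C2–C4 and not C3–C4, invert C2, and close the ring onto C5.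

**9 ⇒ 6 + 8, and 8 ⇒ 7 (cyclopropane bonds C2–C4 and C3–C4).** The diester carbon is delivered as a malonate carbene equivalent, iodonium ylide 8 (from dimethyl malonate 7), to (Z)‑alkene 6. A tethered variant through an allyl diazomalonate would give a bicyclic lactone that has to be reopened, silylated and re‑esterified, and its hydroxy ester tends to relactonise. The intermolecular transfer gives the diester directly. The forward step must be stereospecific (Z to cis) and enantioface‑selective; it is the step that fixes C3.

**6 ⇒ 5 ⇒ 4 ⇒ 2 + 3, and 2 ⇒ 1 (O–Si bonds, alkene from alkyne, aryl–alkynyl bond).** The Z‑cinnamyl geometry is best obtained by semi‑hydrogenation of aryl alkyne 4, itself a Sonogashira product of silylated iodophenol 2 and propargyl alcohol 3. A Z‑selective olefination of an electron‑rich benzaldehyde is less reliable. Keeping allylic alcohol 5 as a discrete intermediate leaves the choice of the C6 protecting group open and provides the branch point for a tethered cyclopropanation if needed. All precursors are commercial (1, 3, 7, 10, 14).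

## Roads not taken

**Alternative 1: decarboxylative palladium [3+2] of a vinyl carbonate.** The cut is O1–C2 and C3–C4. Zerovalent palladium (Pd2(dba)3 with a chiral phosphoramidite) ionises vinylethylene carbonate A1 with loss of CO2. The alkoxide adds to the arylidene carbon of Meldrum's acid derivative A2, and the resulting carbanion attacks the internal allyl carbon to give spiro‑tetrahydrofuran A3. Its merit is real: two achiral partners are joined and C2 and C4 are set in one catalytic asymmetric step, whereas the chosen plan needs a separate asymmetric cyclopropanation. Its weak points for this target are the following.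
- The functional groups land on the wrong carbons: the dicarbonyl sits on C3 and must be trimmed to CH2OAc, while C4 receives a vinyl group.
- The vinyl group must be cleaved, arylated, and then oxidised and reduced again, because aryl addition to a C4 aldehyde favours the C7 epimer.
- The 4‑silyloxyphenyl arylidene is a deactivated acceptor and its oxa‑Michael addition is reversible.

The chosen plan sets against the built‑in enantiocontrol of A3 the fact that its diester is placed on C4, exactly where C7 must grow, so no oxidative cleavage or oxidation‑state detour follows the key step.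

**Alternative 2: Prins–pinacol ring contraction.** The cut is C2–C3 and C4–C5. SnCl4 opens aryl dioxolane A4 to an oxocarbenium ion at C2, which attacks the alkene at C3 through a chair. A pinacol shift of C5 from C7 to C4 then contracts the ring and leaves aryl ketone A5. A5 is the same compound as ketone 15 of the chosen route, so this road is shorter after its key step: it reaches in one operation what the chosen plan reaches four steps after its annulation. Against it stand structural liabilities of A4.
- C7 is a tertiary carbinol carbon that is both 4‑methoxybenzylic and allylic, and is likely to ionise under SnCl4 in competition with the acetal.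
- The alkene is only 1,2‑disubstituted and carries an allylic silyloxy group, so it is a poor nucleophile and generates a secondary cation.
- A4 needs an enantioenriched tertiary diol, and transfer of its chirality depends on which C7 substituent sits equatorial in the chair.

The chosen plan offers a more predictable stereospecific ring formation at the price of three extra functional‑group steps.

**Alternative 3: rhodium carbenoid C–H insertion.** The cut is C2–C3. Rh2(O2CCPh3)4 (divalent rhodium) converts α‑diazo ester A6 into a carbenoid at C3, which inserts into the benzylic ether C2–H bond to give tetrahydrofuran ester A7. Its merit is that C4 and C7, with the anisyl group, are set beforehand by acyclic aldol‑type chemistry, so no late reduction with double stereodifferentiation is needed; in this respect it is better than the chosen plan. A7 is also only an ester reduction and the protecting‑group endgame away from the target. Its weak points are the following.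
- The carbenoid has a hydrogen on C4, so 1,2‑hydride migration competes directly with insertion.
- Two electron‑rich arenes offer sites for aromatic addition.
- The 2,4‑cis relationship must arise from a flexible transition state.
- A6 requires diazo transfer onto an unactivated ester and carries two pre‑set centres, so the sequence before the key step is longer.

The chosen plan accepts a late catalyst‑controlled reduction in exchange for a ring‑forming step whose regio‑ and stereochemical course follows from the substrate.

Key step: step 7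

**Assumption:** which antipode of the side‑arm bis(oxazoline) ligand delivers (2S,3S)‑9 from a (Z)‑aryl alkene of this type is an experimental assignment; the route is written for that antipode, both being accessible from the enantiomeric amino alcohols.

## Route

Step 1
Reactants: 1 4‑iodophenol
Product: 2 (4‑iodophenoxy)triisopropylsilane
Conditions: TIPSCl, imidazole, DMF, rt
Reagents that add atoms: triisopropylsilyl chloride, CC(C)[Si](Cl)(C(C)C)C(C)C
Why: Standard phenol silylation; the bulky aryl triisopropylsilyl ether is chosen to survive Grignard reagents, Lewis acid and hot chloride later and to leave with fluoride at the end.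

Step 2
Reactants: 2 (4‑iodophenoxy)triisopropylsilane; 3 prop‑2‑yn‑1‑ol (propargyl alcohol)
Product: 4 3‑{4‑[(triisopropylsilyl)oxy]phenyl}prop‑2‑yn‑1‑ol
Conditions: PdCl2(PPh3)2 (2 mol %), CuI (4 mol %), Et3N, THF, rt
Reagents that add atoms: none
Why: Sonogashira coupling of an aryl iodide with a terminal alkyne; the free propargylic hydroxyl and the aryl silyl ether are tolerated under amine base at room temperature.

Step 3
Reactants: 4 3‑{4‑[(triisopropylsilyl)oxy]phenyl}prop‑2‑yn‑1‑ol
Product: 5 (Z)‑3‑{4‑[(triisopropylsilyl)oxy]phenyl}prop‑2‑en‑1‑ol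
Conditions: H2 (1 atm), Pd/CaCO3 poisoned with Pb(OAc)2 (Lindlar catalyst), quinoline, EtOAc, rt
Reagents that add atoms: none
Why: Lindlar semi‑hydrogenation adds H2 syn on the catalyst surface and should give the Z‑alkene; quinoline and monitoring of hydrogen uptake guard against over‑reduction.

Step 4
Reactants: 5 (Z)‑3‑{4‑[(triisopropylsilyl)oxy]phenyl}prop‑2‑en‑1‑ol
Product: 6 (Z)‑tert‑butyldiphenyl[(3‑{4‑[(triisopropylsilyl)oxy]phenyl}prop‑2‑en‑1‑yl)oxy]silane
Conditions: TBDPSCl, imidazole, CH2Cl2, 0 °C to rt
Reagents that add atoms: tert‑butyldiphenylsilyl chloride, CC(C)(C)[Si](Cl)(c1ccccc1)c1ccccc1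
Why: Routine silylation of a primary alcohol; the hindered, weakly Lewis‑basic silyl ether keeps the C6 oxygen from interfering with the tin‑mediated step and withstands the Krapcho conditions.

Step 5
Reactants: 7 dimethyl malonate
Product: 8 dimethyl 2‑(phenyl‑λ3‑iodanylidene)propanedioate (phenyliodonium bis(methoxycarbonyl)methanide)
Conditions: PhI(OAc)2, KOH, MeCN, 0 °C
Reagents that add atoms: (diacetoxyiodo)benzene, CC(=O)OI(OC(C)=O)c1ccccc1
Why: Known ylide formation by ligand exchange of the malonate anion on the hypervalent iodine reagent; the ylide precipitates and serves as a safe malonate carbene precursor.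

Step 6
Reactants: 6 (Z)‑tert‑butyldiphenyl[(3‑{4‑[(triisopropylsilyl)oxy]phenyl}prop‑2‑en‑1‑yl)oxy]silane; 8 dimethyl 2‑(phenyl‑λ3‑iodanylidene)propanedioate
Product: 9 dimethyl (2S,3S)‑3‑{[(tert‑butyldiphenylsilyl)oxy]methyl}‑2‑{4‑[(triisopropylsilyl)oxy]phenyl}cyclopropane‑1,1‑dicarboxylate (aryl and silyloxymethyl cis)
Conditions: 8 (1.5 equiv, in portions), Cu(MeCN)4PF6 (10 mol %, monovalent copper), chiral side‑arm bis(oxazoline) ligand (12 mol %), 4 Å MS, toluene, 0 °C
Reagents that add atoms: none
Why: Asymmetric copper–bis(oxazoline) cyclopropanation of an aryl alkene with a phenyliodonium malonate ylide; carbene transfer is concerted, so the Z geometry becomes the cis relationship, and the ligand selects the alkene face, setting C2 and C3 together as (2S,3S).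

Step 7
Reactants: 9 dimethyl (2S,3S)‑3‑{[(tert‑butyldiphenylsilyl)oxy]methyl}‑2‑{4‑[(triisopropylsilyl)oxy]phenyl}cyclopropane‑1,1‑dicarboxylate; 10 paraformaldehyde (source of formaldehyde)
Product: 11 dimethyl (4S,5R)‑4‑{[(tert‑butyldiphenylsilyl)oxy]methyl}‑5‑{4‑[(triisopropylsilyl)oxy]phenyl}oxolane‑3,3‑dicarboxylate (aryl and silyloxymethyl trans)
Conditions: (CH2O)n (5 equiv), Sn(OTf)2 (10 mol %, divalent tin), CH2Cl2, 0 °C to rt
Reagents that add atoms: none
Why: Sn(OTf)2 chelates the geminal diester of 9 and polarises the C2–C4 bond; the formaldehyde oxygen attacks benzylic C2 opposite to C4 (SN2‑like, inversion), giving an oxocarbenium ion paired with a tin malonate enolate. After rotation, the enolate carbon C4 adds to the oxocarbenium carbon C5 and closes the tetrahydrofuran in a 5‑(enolexo)‑endo‑trig aldol‑type step, a mode that is normal for cationic C=O+ acceptors. The closest known reaction type is the Lewis‑acid‑catalysed [3+2] annulation of 2‑arylcyclopropane‑1,1‑diesters with aldehydes, which is stereospecific with inversion at the donor carbon; formaldehyde and a 3‑substituent extend its scope, not its mechanism. The one new stereocentre is C2: inversion of the cis‑cyclopropane places the aryl group trans to the C3 arm, while C3 is untouched and carries the absolute configuration. The step needs cleavage of C2–C4 and not C3–C4, which the 4‑silyloxyphenyl donor secures because only C2 can bear positive charge. It also needs 2,3‑trans selectivity, which is secured twice: the invertive path gives it directly, and any ion‑pair path closes anti to the C3 substituent or equilibrates at the benzylic ether to the same isomer. C4 and C5 are not stereogenic, so no further selectivity is at stake.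

Step 8
Reactants: 11 dimethyl (4S,5R)‑4‑{[(tert‑butyldiphenylsilyl)oxy]methyl}‑5‑{4‑[(triisopropylsilyl)oxy]phenyl}oxolane‑3,3‑dicarboxylate
Product: 12 methyl (3R,4S,5R)‑4‑{[(tert‑butyldiphenylsilyl)oxy]methyl}‑5‑{4‑[(triisopropylsilyl)oxy]phenyl}oxolane‑3‑carboxylate (all‑trans)
Conditions: LiCl, H2O, DMSO, 140 °C
Reagents that add atoms: none
Why: Krapcho dealkoxycarbonylation: chloride demethylates one ester, the carboxylate loses CO2 and water protonates the ester enolate; the hot, weakly basic medium should let C4 settle trans to the C3 arm, and any residual cis isomer is corrected at the ketone stage (step 10).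

Step 9
Reactants: 12 methyl (3R,4S,5R)‑4‑{[(tert‑butyldiphenylsilyl)oxy]methyl}‑5‑{4‑[(triisopropylsilyl)oxy]phenyl}oxolane‑3‑carboxylate
Product: 13 (3R,4S,5R)‑4‑{[(tert‑butyldiphenylsilyl)oxy]methyl}‑N‑methoxy‑N‑methyl‑5‑{4‑[(triisopropylsilyl)oxy]phenyl}oxolane‑3‑carboxamide
Conditions: MeNHOMe·HCl, iPrMgCl, THF, −20 to 0 °C
Reagents that add atoms: N,O‑dimethylhydroxylamine hydrochloride, CNOC.Cl
Why: Direct ester‑to‑Weinreb‑amide exchange by the chloromagnesium amide generated in the flask; silyl ethers and the benzylic ring ether are inert at this temperature and C4 stays in its thermodynamic configuration.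

Step 10
Reactants: 13 (3R,4S,5R)‑4‑{[(tert‑butyldiphenylsilyl)oxy]methyl}‑N‑methoxy‑N‑methyl‑5‑{4‑[(triisopropylsilyl)oxy]phenyl}oxolane‑3‑carboxamide; 14 (4‑methoxyphenyl)magnesium bromide
Product: 15 [(3R,4S,5R)‑4‑{[(tert‑butyldiphenylsilyl)oxy]methyl}‑5‑{4‑[(triisopropylsilyl)oxy]phenyl}oxolan‑3‑yl](4‑methoxyphenyl)methanone
Conditions: 14 (0.5 M in THF), THF, 0 °C; aq. NH4Cl; then DBU (0.2 equiv), CH2Cl2, rt
Reagents that add atoms: none
Why: Weinreb ketone synthesis: the chelated tetrahedral adduct prevents over‑addition and gives the aryl ketone on work‑up; brief DBU treatment equilibrates C4 (now α to an aryl ketone) to the arrangement trans to the C3 arm, completing the three ring centres.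

Step 11
Reactants: 15 [(3R,4S,5R)‑4‑{[(tert‑butyldiphenylsilyl)oxy]methyl}‑5‑{4‑[(triisopropylsilyl)oxy]phenyl}oxolan‑3‑yl](4‑methoxyphenyl)methanone
Product: 16 (S)‑[(3R,4S,5R)‑4‑{[(tert‑butyldiphenylsilyl)oxy]methyl}‑5‑{4‑[(triisopropylsilyl)oxy]phenyl}oxolan‑3‑yl](4‑methoxyphenyl)methanol
Conditions: 2‑methyl‑CBS‑oxazaborolidine (0.3 equiv, whichever enantiomer leads to 16), BH3·SMe2, THF, −20 °C; MeOH quench
Reagents that add atoms: none
Why: Corey–Bakshi–Shibata reduction: with the aryl group as the large substituent the chosen catalyst enantiomer delivers hydride to the face that gives the (S)‑carbinol, and Felkin–Anh attack anti to the C4–C3 bond favours the same face, so catalyst and substrate should be matched in setting C7.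

Step 12
Reactants: 16 (S)‑[(3R,4S,5R)‑4‑{[(tert‑butyldiphenylsilyl)oxy]methyl}‑5‑{4‑[(triisopropylsilyl)oxy]phenyl}oxolan‑3‑yl](4‑methoxyphenyl)methanol
Product: 17 4‑[(2R,3S,4R)‑3‑(hydroxymethyl)‑4‑[(S)‑hydroxy(4‑methoxyphenyl)methyl]oxolan‑2‑yl]phenol
Conditions: Bu4NF (4 equiv), AcOH (4 equiv), THF, 0 °C to rt
Reagents that add atoms: none
Why: Fluoride cleaves both the aryl triisopropylsilyl and the primary tert‑butyldiphenylsilyl ether; acetic acid buffering keeps the medium near neutral so that neither the 4‑hydroxyphenyl benzylic ether nor the anisyl carbinol is opened or ionised.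

Step 13
Reactants: 17 4‑[(2R,3S,4R)‑3‑(hydroxymethyl)‑4‑[(S)‑hydroxy(4‑methoxyphenyl)methyl]oxolan‑2‑yl]phenol
Product: 18 [(2R,3S,4R)‑4‑[(S)‑acetoxy(4‑methoxyphenyl)methyl]‑2‑(4‑acetoxyphenyl)oxolan‑3‑yl]methyl acetate
Conditions: Ac2O, pyridine, DMAP (cat.), CH2Cl2, 0 °C to rt
Reagents that add atoms: acetic anhydride, CC(=O)OC(C)=O
Why: DMAP‑catalysed acetylation of all three hydroxyls, including the hindered benzylic one; the basic, non‑ionising medium preserves C2 and C7.

Step 14
Reactants: 18 [(2R,3S,4R)‑4‑[(S)‑acetoxy(4‑methoxyphenyl)methyl]‑2‑(4‑acetoxyphenyl)oxolan‑3‑yl]methyl acetate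
Product: 19 [(2R,3S,4R)‑4‑[(S)‑acetoxy(4‑methoxyphenyl)methyl]‑2‑(4‑hydroxyphenyl)oxolan‑3‑yl]methyl acetate (CNP0231272.1)
Conditions: pyrrolidine (1.5 equiv), CH2Cl2, 0 °C
Reagents that add atoms: none
Why: Chemoselective aminolysis: an aryl acetate is a far better acyl donor than an alkyl acetate (phenoxide leaving group), so a secondary amine at low temperature should remove only the phenolic acetate and give the target.

## Compound list

1 | 4‑iodophenol | Oc1ccc(I)cc1 | starting material
2 | (4‑iodophenoxy)triisopropylsilane | CC(C)[Si](Oc1ccc(I)cc1)(C(C)C)C(C)C | intermediate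
3 | prop‑2‑yn‑1‑ol (propargyl alcohol) | C#CCO | starting material
4 | 3‑{4‑[(triisopropylsilyl)oxy]phenyl}prop‑2‑yn‑1‑ol | OCC#Cc1ccc(O[Si](C(C)C)(C(C)C)C(C)C)cc1 | intermediate
5 | (Z)‑3‑{4‑[(triisopropylsilyl)oxy]phenyl}prop‑2‑en‑1‑ol | OC/C=C\c1ccc(O[Si](C(C)C)(C(C)C)C(C)C)cc1 | intermediate
6 | (Z)‑tert‑butyldiphenyl[(3‑{4‑[(triisopropylsilyl)oxy]phenyl}prop‑2‑en‑1‑yl)oxy]silane | CC(C)(C)[Si](OC/C=C\c1ccc(O[Si](C(C)C)(C(C)C)C(C)C)cc1)(c1ccccc1)c1ccccc1 | intermediate
7 | dimethyl malonate | COC(=O)CC(=O)OC | starting material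
8 | dimethyl 2‑(phenyl‑λ3‑iodanylidene)propanedioate | COC(=O)[C-](C(=O)OC)[I+]c1ccccc1 | intermediate
9 | dimethyl (2S,3S)‑3‑{[(tert‑butyldiphenylsilyl)oxy]methyl}‑2‑{4‑[(triisopropylsilyl)oxy]phenyl}cyclopropane‑1,1‑dicarboxylate (cis) | COC(=O)C1(C(=O)OC)[C@H](c2ccc(O[Si](C(C)C)(C(C)C)C(C)C)cc2)[C@@H]1CO[Si](c2ccccc2)(c2ccccc2)C(C)(C)C | intermediate
10 | paraformaldehyde (formaldehyde source; monomer unit shown) | C=O | starting material
11 | dimethyl (4S,5R)‑4‑{[(tert‑butyldiphenylsilyl)oxy]methyl}‑5‑{4‑[(triisopropylsilyl)oxy]phenyl}oxolane‑3,3‑dicarboxylate | COC(=O)C1(C(=O)OC)CO[C@@H](c2ccc(O[Si](C(C)C)(C(C)C)C(C)C)cc2)[C@@H]1CO[Si](c2ccccc2)(c2ccccc2)C(C)(C)C | intermediate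
12 | methyl (3R,4S,5R)‑4‑{[(tert‑butyldiphenylsilyl)oxy]methyl}‑5‑{4‑[(triisopropylsilyl)oxy]phenyl}oxolane‑3‑carboxylate | COC(=O)[C@H]1CO[C@@H](c2ccc(O[Si](C(C)C)(C(C)C)C(C)C)cc2)[C@@H]1CO[Si](c2ccccc2)(c2ccccc2)C(C)(C)C | intermediate
13 | (3R,4S,5R)‑4‑{[(tert‑butyldiphenylsilyl)oxy]methyl}‑N‑methoxy‑N‑methyl‑5‑{4‑[(triisopropylsilyl)oxy]phenyl}oxolane‑3‑carboxamide | CON(C)C(=O)[C@H]1CO[C@@H](c2ccc(O[Si](C(C)C)(C(C)C)C(C)C)cc2)[C@@H]1CO[Si](c2ccccc2)(c2ccccc2)C(C)(C)C | intermediate
14 | (4‑methoxyphenyl)magnesium bromide | COc1ccc([Mg]Br)cc1 | starting material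
15 | [(3R,4S,5R)‑4‑{[(tert‑butyldiphenylsilyl)oxy]methyl}‑5‑{4‑[(triisopropylsilyl)oxy]phenyl}oxolan‑3‑yl](4‑methoxyphenyl)methanone | COc1ccc(C(=O)[C@H]2CO[C@@H](c3ccc(O[Si](C(C)C)(C(C)C)C(C)C)cc3)[C@@H]2CO[Si](c3ccccc3)(c3ccccc3)C(C)(C)C)cc1 | intermediate
16 | (S)‑[(3R,4S,5R)‑4‑{[(tert‑butyldiphenylsilyl)oxy]methyl}‑5‑{4‑[(triisopropylsilyl)oxy]phenyl}oxolan‑3‑yl](4‑methoxyphenyl)methanol | COc1ccc([C@@H](O)[C@H]2CO[C@@H](c3ccc(O[Si](C(C)C)(C(C)C)C(C)C)cc3)[C@@H]2CO[Si](c3ccccc3)(c3ccccc3)C(C)(C)C)cc1 | intermediate
17 | 4‑[(2R,3S,4R)‑3‑(hydroxymethyl)‑4‑[(S)‑hydroxy(4‑methoxyphenyl)methyl]oxolan‑2‑yl]phenol | COc1ccc([C@@H](O)[C@H]2CO[C@@H](c3ccc(O)cc3)[C@@H]2CO)cc1 | intermediate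
18 | [(2R,3S,4R)‑4‑[(S)‑acetoxy(4‑methoxyphenyl)methyl]‑2‑(4‑acetoxyphenyl)oxolan‑3‑yl]methyl acetate | COc1ccc([C@@H](OC(C)=O)[C@H]2CO[C@@H](c3ccc(OC(C)=O)cc3)[C@@H]2COC(C)=O)cc1 | intermediate
19 | [(2R,3S,4R)‑4‑[(S)‑acetoxy(4‑methoxyphenyl)methyl]‑2‑(4‑hydroxyphenyl)oxolan‑3‑yl]methyl acetate | COc1ccc([C@@H](OC(C)=O)[C@H]2CO[C@@H](c3ccc(O)cc3)[C@@H]2COC(C)=O)cc1 | target

## Step count and weakest steps

Total steps: 14. Longest linear sequence: 13 (steps 1–4 and 6–14, from 1 to 19); step 5 is a one‑step side branch.

**Step 7 (key step).** Formaldehyde is a weak oxygen nucleophile and is released slowly from the polymer. Capture of the tin‑activated cyclopropane may therefore be slower than cis‑to‑trans isomerisation of the cyclopropane, or than ring opening by the hydroxyl end groups and water that paraformaldehyde carries. Partial ionisation at C2 could also erode the trans selectivity. A stepwise fallback sets out from 9 and forms the same two bonds in separate operations. Sc(OTf)3‑catalysed ring opening of 9 with methanol (invertive attack at C2) would give γ‑methoxy malonate F1. Base‑catalysed hydroxymethylation of its malonate C–H (paraformaldehyde, K2CO3, THF) would give hydroxymethyl malonate F2. BF3·OEt2 at low temperature would then ionise the 4‑silyloxybenzylic methyl ether, and the primary hydroxyl would capture C2 trans to the C3 arm, with loss of methanol. The fallback comes back to the route at 11.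

**Step 6.** The face selectivity of the copper carbene on a Z‑alkene with a bulky allylic silyl ether may be insufficient. The electron‑rich arene could also divert the transfer to a stepwise path that leaks to the trans cyclopropane. A tethered fallback sets out from allylic alcohol 5.
- Acylation with methyl 3‑chloro‑3‑oxopropanoate (pyridine, CH2Cl2) gives allyl methyl malonate F3.
- Diazo transfer (4‑acetamidobenzenesulfonyl azide, Et3N, MeCN) gives diazomalonate F4.
- Intramolecular cyclopropanation (Cu(MeCN)4PF6, tert‑butyl bis(oxazoline)) is geometrically constrained to the endo‑aryl bicyclic lactone F5.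
- LiOH (THF–H2O, 0 °C) opens the strained lactone to hydroxy acid F6.
- TBDPSCl and imidazole, with a mild carbonate work‑up to free the carboxylate, give silyloxy acid F7.
- MeI and K2CO3 in DMF esterify it, and the fallback comes back to the route at 9.

**Step 8.** Hot chloride in wet DMSO may strip the aryl silyl ether, and kinetic protonation may leave much of the 3,4‑cis ester. A two‑stage fallback sets out from 11. Me3SnOH in 1,2‑dichloroethane at 80 °C hydrolyses one ester under neutral conditions, presumably the less hindered one, to malonic half‑ester F8. Heating F8 in toluene with catalytic Et3N removes CO2, and the fallback comes back to the route at 12. The C4 configuration is again finalised at 15.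

**Step 11.** The α‑branched ring carbon may compete with the aryl group as the "large" substituent in the oxazaborolidine complex, giving poor facial selectivity. A substrate‑controlled fallback sets out from 15: reduction with LiBH(s‑Bu)3 in THF at −78 °C relies only on Felkin–Anh control from C4, which the analysis above predicts to favour the same carbinol. It comes back to the route at 16.

## Further compounds

F1 | step 7 | dimethyl 2‑[(2S,3R)‑1‑[(tert‑butyldiphenylsilyl)oxy]‑3‑methoxy‑3‑{4‑[(triisopropylsilyl)oxy]phenyl}propan‑2‑yl]propanedioate | CO[C@@H](c1ccc(O[Si](C(C)C)(C(C)C)C(C)C)cc1)[C@H](CO[Si](c1ccccc1)(c1ccccc1)C(C)(C)C)C(C(=O)OC)C(=O)OC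
F2 | step 7 | dimethyl 2‑[(2S,3R)‑1‑[(tert‑butyldiphenylsilyl)oxy]‑3‑methoxy‑3‑{4‑[(triisopropylsilyl)oxy]phenyl}propan‑2‑yl]‑2‑(hydroxymethyl)propanedioate | CO[C@@H](c1ccc(O[Si](C(C)C)(C(C)C)C(C)C)cc1)[C@H](CO[Si](c1ccccc1)(c1ccccc1)C(C)(C)C)C(CO)(C(=O)OC)C(=O)OC
F3 | step 6 | methyl (Z)‑3‑{4‑[(triisopropylsilyl)oxy]phenyl}prop‑2‑en‑1‑yl propanedioate | COC(=O)CC(=O)OC/C=C\c1ccc(O[Si](C(C)C)(C(C)C)C(C)C)cc1
F4 | step 6 | methyl (Z)‑3‑{4‑[(triisopropylsilyl)oxy]phenyl}prop‑2‑en‑1‑yl 2‑diazopropanedioate | COC(=O)C(=[N+]=[N-])C(=O)OC/C=C\c1ccc(O[Si](C(C)C)(C(C)C)C(C)C)cc1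
F5 | step 6 | methyl (1R,5S,6S)‑2‑oxo‑6‑{4‑[(triisopropylsilyl)oxy]phenyl}‑3‑oxabicyclo[3.1.0]hexane‑1‑carboxylate (aryl endo) | COC(=O)[C@@]12[C@H](c3ccc(O[Si](C(C)C)(C(C)C)C(C)C)cc3)[C@@H]1COC2=O
F6 | step 6 | (1S,2S,3S)‑3‑(hydroxymethyl)‑1‑(methoxycarbonyl)‑2‑{4‑[(triisopropylsilyl)oxy]phenyl}cyclopropane‑1‑carboxylic acid (acid cis to aryl and hydroxymethyl) | COC(=O)[C@@]1(C(=O)O)[C@H](c2ccc(O[Si](C(C)C)(C(C)C)C(C)C)cc2)[C@@H]1CO
F7 | step 6 | (1S,2S,3S)‑3‑{[(tert‑butyldiphenylsilyl)oxy]methyl}‑1‑(methoxycarbonyl)‑2‑{4‑[(triisopropylsilyl)oxy]phenyl}cyclopropane‑1‑carboxylic acid | COC(=O)[C@@]1(C(=O)O)[C@H](c2ccc(O[Si](C(C)C)(C(C)C)C(C)C)cc2)[C@@H]1CO[Si](c2ccccc2)(c2ccccc2)C(C)(C)C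
F8 | step 8 | (3S,4S,5R)‑4‑{[(tert‑butyldiphenylsilyl)oxy]methyl}‑3‑(methoxycarbonyl)‑5‑{4‑[(triisopropylsilyl)oxy]phenyl}oxolane‑3‑carboxylic acid (acid trans to the C4 side chain) | OC(=O)[C@@]1(C(=O)OC)CO[C@@H](c2ccc(O[Si](C(C)C)(C(C)C)C(C)C)cc2)[C@@H]1CO[Si](c2ccccc2)(c2ccccc2)C(C)(C)C
F0 | step 11 | none | none
A1 | alternative 1 | 4‑vinyl‑1,3‑dioxolan‑2‑one (vinylethylene carbonate) | C=CC1COC(=O)O1
A2 | alternative 1 | 5‑{4‑[(tert‑butyldimethylsilyl)oxy]benzylidene}‑2,2‑dimethyl‑1,3‑dioxane‑4,6‑dione | CC1(C)OC(=O)C(=Cc2ccc(O[Si](C)(C)C(C)(C)C)cc2)C(=O)O1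
A3 | alternative 1 | 2,4‑cis‑2‑{4‑[(tert‑butyldimethylsilyl)oxy]phenyl}‑4‑vinyltetrahydrofuran spiro‑fused at C3 to 2,2‑dimethyl‑1,3‑dioxane‑4,6‑dione | CC1(C)OC(=O)C2(C(=O)O1)[C@@H](C=C)CO[C@H]2c1ccc(O[Si](C)(C)C(C)(C)C)cc1
A4 | alternative 2 | (4S)‑4‑[(E)‑3‑[(tert‑butyldiphenylsilyl)oxy]prop‑1‑en‑1‑yl]‑4‑(4‑methoxyphenyl)‑2‑{4‑[(triisopropylsilyl)oxy]phenyl}‑1,3‑dioxolane (carbinol configuration as required by a chair with the anisyl group equatorial; acetal carbon unassigned) | COc1ccc(cc1)[C@@]2(/C=C/CO[Si](c3ccccc3)(c3ccccc3)C(C)(C)C)COC(c3ccc(O[Si](C(C)C)(C(C)C)C(C)C)cc3)O2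
A5 | alternative 2 | [(3R,4S,5R)‑4‑{[(tert‑butyldiphenylsilyl)oxy]methyl}‑5‑{4‑[(triisopropylsilyl)oxy]phenyl}oxolan‑3‑yl](4‑methoxyphenyl)methanone | COc1ccc(C(=O)[C@H]2CO[C@@H](c3ccc(O[Si](C(C)C)(C(C)C)C(C)C)cc3)[C@@H]2CO[Si](c4ccccc4)(c4ccccc4)C(C)(C)C)cc1
A6 | alternative 3 | methyl 4‑[(tert‑butyldimethylsilyl)oxy]‑2‑diazo‑4‑(4‑methoxyphenyl)‑3‑[({4‑[(triisopropylsilyl)oxy]benzyl}oxy)methyl]butanoate, C4 and C7 configured as in the target | COc1ccc([C@@H](O[Si](C)(C)C(C)(C)C)[C@@H](COCc2ccc(O[Si](C(C)C)(C(C)C)C(C)C)cc2)C(=[N+]=[N-])C(=O)OC)cc1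
A7 | alternative 3 | methyl all‑trans‑4‑[(S)‑[(tert‑butyldimethylsilyl)oxy](4‑methoxyphenyl)methyl]‑2‑{4‑[(triisopropylsilyl)oxy]phenyl}oxolane‑3‑carboxylate | COc1ccc([C@@H](O[Si](C)(C)C(C)(C)C)[C@H]2CO[C@@H](c3ccc(O[Si](C(C)C)(C(C)C)C(C)C)cc3)[C@@H]2C(=O)OC)cc1
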